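The vessel is a closed, stirred two-phase flask: reagent crosses from the second phase into the reaction phase, meets starting material there and gives target, which can turn into its isomer.

| flask | starting material | reagent in the second phase | remark | time | volume of the second phase over the first |
|---|---|---|---|---|---|
| eta | 0.050 M | 2.1 equiv | run made earlier |  |  |
| zeta | 0.050 M | 3.3 equiv | run made earlier |  |  |
| beta | 0.10 M | 1.5 equiv | run made earlier |  |  |
| flask | 0.050 M | 1.50 equiv |  | 10 d | 1.0 |

| run | time / d | target / % | starting material / % |
|---|---|---|---|
| eta | 2.08 | 22.4 | 44.9 |
| eta | 4.00 | 21.6 | 12.8 |
| eta | 6.00 | 15.3 | 1.1 |
| eta | 8.00 | 12.5 | 0 |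
| eta | 10.0 | 11.6 | 0.3 |
| eta | 12.0 | 12.2 | 0 |
| zeta | 0.833 | 22.5 | 66.5 |
| zeta | 2.50 | 30.8 | 12.0 |
| zeta | 4.00 | 18.1 | 1.1 |
| zeta | 6.00 | 12.5 | 0.5 |
| zeta | 10.0 | 13.3 | 0.2 |
| zeta | 12.0 | 11.4 | 0 |
| beta | 1.04 | 12.9 | 77.7 |
| beta | 1.67 | 14.3 | 63.6 |
| beta | 3.00 | 17.1 | 39.7 |
| beta | 6.00 | 14.9 | 7.6 |
| beta | 12.0 | 10.3 | 0 |

(each reading ± 0.5 percentage points)

- a species is counted by the starting material in it: one side product counts as two
- in the second phase: reagent in the second phase; everything else is in the first
- charges count per volume of the first phase; a concentration in a rate is the amount of a species over the volume of its own phase; every rate counts per litre of the first phase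
- the numbers in the tables scatter by 0.5 percentage points (one standard deviation)
- steps under discussion: reagent in the reaction phase <-> reagent in the second phase; starting material + reagent in the reaction phase -> target; 2 reagent in the reaction phase -> self-condensation product; target <-> isomer of the product; starting material + target -> side product
- the earlier runs hold the two phases in the same ratio of volumes as the flask asked about

- amount of target at 10 d, in percent of the starting material charged
- the change that raises the amount of target at 10 d, in percent of the starting material charged most ("none" if none brings more than 2 percentage points) (oak / alder / none)
- amount of target at 10 d, in percent of the starting material charged, after oak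

In the eta and zeta runs, the target falls to a level and stays there once starting material is within the scatter of zero. We take the mean of those late readings:

s = 12.2%

We call s the plateau share, the fraction of reacted starting material standing as target in those late readings, and we read it as thermodynamic control between target and isomer. The zero of our scale is an even split, half of what has reacted, and s lies far below that.

Now we turn the question round. One way for oak to gain more than 2 percentage points is a plateau that moves with the reagent charge. Yet the means are:

eta: 12.1%; zeta: 12.4%

They differ by 0.3 points, less than that margin. Either change could also gain if the flask were still rising at 10 d. But the beta run, at the same equivalents and twice the starting concentration, shows its highest target reading at 3.00 d and 7.6% starting material at 6.00 d.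

So our own reckoning gives s for the flask and the zeta mean for oak, and we expect neither change to gain more than 2 points. The forecast gives 12% for the flask, none as the best change and 12.4% after oak, adding that “Alder only speeds the approach to the same plateau”.

The flask gives 12.6% at 10 d, with 0.512% starting material left. The answer for the best change is none: oak moves the target by −0.59 points to 12.0%, and alder moves it by −0.66 points.

    reagent in the reaction phase ⇌ reagent in the second phase, rate k1*([reagent in the reaction phase] - [reagent in the second phase]/K1) per volume of the first phase (partition coefficient = 1.40, kL = 0.00957 h⁻¹)
    starting material + reagent in the reaction phase → target (k = 6.52 L mol⁻¹ h⁻¹)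
    2 reagent in the reaction phase → self-condensation product (k = 0.159 L mol⁻¹ h⁻¹)
    target ⇌ isomer of the product (K = 6.90, k = 0.0439 h⁻¹)
    starting material + target → side product (k = 0.0809 L mol⁻¹ h⁻¹)

Multiplying s by the reacted part of the charge:

flask at 10 d: 12.1%, against 12.6% found

The same flask read at 4.0 d still has 32% of its starting material:

neighbour: 8.34%

That neighbour holds 17.0% target, twice the reckoned amount.

The data are calculated for an exercise; noise was put on by code.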